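**Retrosynthetic overview**
1. The acid and the phenol are unmasked last (methyl ester, aryl acetate). Just before that, the C3 hydroxyl left by the cyclisation is removed by radical deoxygenation.
2. Key disconnection: C4–C5 and C9–C10 are cut together, back to an acyclic (2R,3R)-epoxy-diene that already carries the coumarate. A Cp2TiCl radical cascade closes ring A, then ring B, and sets the 8(17)-methylene in one operation.
3. The epoxide comes from Sharpless epoxidation of an (E)-allylic alcohol, made by SeO2 oxidation of the terminal isopropylidene of methyl (S)-2,3-dihydrogeranylgeranoate.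
4. That C20 ester comes from farnesol: bromide, allyl Grignard coupling, cross-metathesis with methyl acrylate, then Cu-catalysed asymmetric methyl addition (sets C13).

Assumption: (S)-Tol-BINAP is taken as the ligand antipode that gives the 3S ester in step 4 (the (R)-ligand is the mirror-image choice); bicyclic compounds carry labdane numbering, and the target is the ent-labdane (4S,5S,9R,10S,13S) with C18 equatorial.

**Route**

Step 1
Reactants: 1 (2E,6E)-farnesol
Product: 2 (2E,6E)-farnesyl bromide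
Conditions: PBr3 (0.4 equiv), Et2O, −10 to 0 °C
Reagents that add atoms: phosphorus tribromide, BrP(Br)Br
Why: SN2 bromination of the primary allylic alcohol through its phosphite ester occurs at low temperature without allylic transposition, so both E-alkenes are kept.

Step 2
Reactants: 2 (2E,6E)-farnesyl bromide; 3 allylmagnesium bromide
Product: 4 (5E,9E)-6,10,14-trimethylpentadeca-1,5,9,13-tetraene
Conditions: allylmagnesium bromide (1.5 equiv), THF/Et2O, −20 → 0 °C
Reagents that add atoms: none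
Why: Grignard allyl–allyl coupling goes by SN2 at the primary carbon, because SN2′ attack would have to build a quaternary centre, and the trisubstituted alkenes are untouched.

Step 3
Reactants: 4 (5E,9E)-6,10,14-trimethylpentadeca-1,5,9,13-tetraene; 5 methyl acrylate
Product: 6 methyl (2E,6E,10E)-7,11,15-trimethylhexadeca-2,6,10,14-tetraenoate
Conditions: methyl acrylate (4 equiv), second-generation Hoveyda–Grubbs catalyst RuCl2(H2IMes)(=CH-C6H4-2-OiPr) (2 mol%), CH2Cl2, 40 °C
Reagents that add atoms: none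
Why: Olefin cross-metathesis engages only the monosubstituted terminal alkene (the trisubstituted ones are far slower) and pairs it with the electron-poor acrylate to give the E-enoate.

Step 4
Reactants: 6 methyl (2E,6E,10E)-7,11,15-trimethylhexadeca-2,6,10,14-tetraenoate
Product: 7 methyl (3S,6E,10E)-3,7,11,15-tetramethylhexadeca-6,10,14-trienoate
Conditions: MeMgBr (4 equiv), CuI (2 mol%), (S)-Tol-BINAP (3 mol%), t-BuOMe, −20 °C; then 1 M HCl
Reagents that add atoms: methylmagnesium bromide, C[Mg]Br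
Why: Copper-catalysed asymmetric conjugate addition of the Grignard reagent delivers methyl to one face of the E-enoate under ligand control and sets C13 (3S here), with 1,2-addition suppressed at low temperature.

Step 5
Reactants: 7 methyl (3S,6E,10E)-3,7,11,15-tetramethylhexadeca-6,10,14-trienoate
Product: 8 methyl (3S,6E,10E,14E)-16-hydroxy-3,7,11,15-tetramethylhexadeca-6,10,14-trienoate
Conditions: SeO2 (0.2 equiv), t-BuOOH (2.5 equiv), salicylic acid (0.1 equiv), CH2Cl2, 0 °C → rt, stopped at partial conversion and 7 recycled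
Reagents that add atoms: tert-butyl hydroperoxide, CC(C)(C)OO; selenium dioxide, O=[Se]=O
Why: Catalytic SeO2 allylic oxidation (ene reaction then [2,3]-shift) attacks the least hindered terminal isopropylidene and hydroxylates its (E)-methyl group.

Step 6
Reactants: 8 methyl (3S,6E,10E,14E)-16-hydroxy-3,7,11,15-tetramethylhexadeca-6,10,14-trienoate
Product: 9 methyl (3S,6E,10E)-13-[(2R,3R)-3-(hydroxymethyl)-3-methyloxiran-2-yl]-3,7,11-trimethyltrideca-6,10-dienoate
Conditions: Ti(OiPr)4 (0.1 equiv), D-(−)-diisopropyl tartrate (0.12 equiv), t-BuOOH (2 equiv), 4 Å MS, CH2Cl2, −25 °C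
Reagents that add atoms: tert-butyl hydroperoxide, CC(C)(C)OO
Why: Sharpless asymmetric epoxidation touches only the allylic-alcohol alkene, and D-(−)-tartrate delivers oxygen to the face that gives the (2R,3R)-epoxide, the centre that later fixes the absolute sense of the cyclisation.

Step 7
Reactants: 9 methyl (3S,6E,10E)-13-[(2R,3R)-3-(hydroxymethyl)-3-methyloxiran-2-yl]-3,7,11-trimethyltrideca-6,10-dienoate; 10 (E)-4-acetoxycinnamic acid
Product: 11 methyl (3S,6E,10E)-13-[(2R,3R)-3-{[(E)-3-(4-acetoxyphenyl)prop-2-enoyl]oxymethyl}-3-methyloxiran-2-yl]-3,7,11-trimethyltrideca-6,10-dienoate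
Conditions: EDC·HCl (1.5 equiv), DMAP (0.2 equiv), CH2Cl2, 0 °C → rt
Reagents that add atoms: none
Why: Steglich esterification acylates the primary epoxy alcohol under neutral conditions that leave the epoxide and the aryl acetate intact.

Step 8
Reactants: 11 methyl (3S,6E,10E)-13-[(2R,3R)-3-{[(E)-3-(4-acetoxyphenyl)prop-2-enoyl]oxymethyl}-3-methyloxiran-2-yl]-3,7,11-trimethyltrideca-6,10-dienoate
Product: 13 methyl (3R,4S,5S,9R,10S,13S)-18-[(E)-4-acetoxycinnamoyloxy]-3-hydroxylabd-8(17)-en-15-oate, via trimethylsilyl ether 12 (not isolated)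
Conditions: Cp2TiCl2 (0.3 equiv), Mn dust (8 equiv), Me3SiCl (4 equiv), 2,4,6-collidine (7 equiv), THF (0.01 M), rt; then 1 M HCl, THF, 0 °C
Reagents that add atoms: none
Why: Titanocene-mediated radical epoxypolyene cyclisation: Cp2TiCl (trivalent titanium) opens the epoxide to the tertiary C4 radical, which closes ring A (C4–C5) and then ring B (C9–C10) by two chair-like 6-endo additions with the C3–O group equatorial (3R thereby fixes 5S, 9R, 10S), the bulkier acyloxymethyl arm equatorial at C4 (4S), and Ti-assisted β-hydride loss from the C8 radical giving the exocyclic alkene.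

Step 9
Reactants: 13 methyl (3R,4S,5S,9R,10S,13S)-18-[(E)-4-acetoxycinnamoyloxy]-3-hydroxylabd-8(17)-en-15-oate
Product: 14 methyl (3R,4S,5S,9R,10S,13S)-18-[(E)-4-acetoxycinnamoyloxy]-3-(phenoxythiocarbonyloxy)labd-8(17)-en-15-oate
Conditions: PhOC(S)Cl (2 equiv), pyridine (4 equiv), DMAP (0.3 equiv), CH2Cl2, rt
Reagents that add atoms: O-phenyl chlorothionoformate, S=C(Cl)Oc1ccccc1
Why: DMAP-catalysed acylation of the equatorial secondary alcohol gives the thionocarbonate needed for Barton–McCombie deoxygenation and changes no stereocentre.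

Step 10
Reactants: 14 methyl (3R,4S,5S,9R,10S,13S)-18-[(E)-4-acetoxycinnamoyloxy]-3-(phenoxythiocarbonyloxy)labd-8(17)-en-15-oate
Product: 15 methyl (4S,5S,9R,10S,13S)-18-[(E)-4-acetoxycinnamoyloxy]labd-8(17)-en-15-oate
Conditions: Bu3SnH (2 equiv), AIBN (0.2 equiv), toluene, 100 °C
Reagents that add atoms: none
Why: Barton–McCombie radical deoxygenation: the stannyl radical adds to C=S, the C3–O bond fragments, and the secondary radical is reduced by Bu3SnH faster than it can reach the cinnamate or the exocyclic alkene, so C3 becomes CH2 and no other centre is touched.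

Step 11
Reactants: 15 methyl (4S,5S,9R,10S,13S)-18-[(E)-4-acetoxycinnamoyloxy]labd-8(17)-en-15-oate
Product: 17 (4S,5S,9R,10S,13S)-18-[(E)-4-hydroxycinnamoyloxy]labd-8(17)-en-15-oic acid, via phenol methyl ester 16 (not isolated)
Conditions: LiOH (5 equiv), THF/H2O 3:1, 0 °C → rt; then 1 M HCl to pH 3, 0 °C
Reagents that add atoms: lithium hydroxide, [Li+].[OH-]
Why: Chemoselective saponification: the aryl acetate goes first and the unhindered methyl ester next, while the neopentyl coumarate survives because the phenolate formed in the first cleavage makes it a poor electrophile.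

**Compound list**
1 | (2E,6E)-farnesol | CC(C)=CCC/C(C)=C/CC/C(C)=C/CO | starting material
2 | (2E,6E)-farnesyl bromide | CC(C)=CCC/C(C)=C/CC/C(C)=C/CBr | intermediate
3 | allylmagnesium bromide | C=CC[Mg]Br | starting material
4 | (5E,9E)-6,10,14-trimethylpentadeca-1,5,9,13-tetraene | C=CCC/C=C(\C)CC/C=C(\C)CCC=C(C)C | intermediate
5 | methyl acrylate | C=CC(=O)OC | starting material
6 | methyl (2E,6E,10E)-7,11,15-trimethylhexadeca-2,6,10,14-tetraenoate | COC(=O)/C=C/CC/C=C(\C)CC/C=C(\C)CCC=C(C)C | intermediate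
7 | methyl (3S,6E,10E)-3,7,11,15-tetramethylhexadeca-6,10,14-trienoate | COC(=O)C[C@@H](C)CC/C=C(\C)CC/C=C(\C)CCC=C(C)C | intermediate
8 | methyl (3S,6E,10E,14E)-16-hydroxy-3,7,11,15-tetramethylhexadeca-6,10,14-trienoate | COC(=O)C[C@@H](C)CC/C=C(\C)CC/C=C(\C)CC/C=C(\C)CO | intermediate
9 | methyl (3S,6E,10E)-13-[(2R,3R)-3-(hydroxymethyl)-3-methyloxiran-2-yl]-3,7,11-trimethyltrideca-6,10-dienoate | COC(=O)C[C@@H](C)CC/C=C(\C)CC/C=C(\C)CC[C@H]1O[C@]1(C)CO | intermediate
10 | (E)-4-acetoxycinnamic acid | CC(=O)Oc1ccc(/C=C/C(=O)O)cc1 | starting material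
11 | (E)-4-acetoxycinnamate ester of 9 (epoxy-diene cyclisation substrate) | COC(=O)C[C@@H](C)CC/C=C(\C)CC/C=C(\C)CC[C@H]1O[C@]1(C)COC(=O)/C=C/c2ccc(OC(C)=O)cc2 | intermediate
12 | methyl (3R,4S,5S,9R,10S,13S)-18-[(E)-4-acetoxycinnamoyloxy]-3-(trimethylsilyloxy)labd-8(17)-en-15-oate (not isolated) | C=C1CC[C@@H]2[C@@](C)(COC(=O)/C=C/c3ccc(OC(C)=O)cc3)[C@H](O[Si](C)(C)C)CC[C@@]2(C)[C@@H]1CC[C@H](C)CC(=O)OC | intermediate
13 | methyl (3R,4S,5S,9R,10S,13S)-18-[(E)-4-acetoxycinnamoyloxy]-3-hydroxylabd-8(17)-en-15-oate (trans-decalin; 3-OH equatorial, cis to C20; C18 equatorial) | C=C1CC[C@@H]2[C@@](C)(COC(=O)/C=C/c3ccc(OC(C)=O)cc3)[C@H](O)CC[C@@]2(C)[C@@H]1CC[C@H](C)CC(=O)OC | intermediate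
14 | methyl (3R,4S,5S,9R,10S,13S)-18-[(E)-4-acetoxycinnamoyloxy]-3-(phenoxythiocarbonyloxy)labd-8(17)-en-15-oate | C=C1CC[C@@H]2[C@@](C)(COC(=O)/C=C/c3ccc(OC(C)=O)cc3)[C@H](OC(=S)Oc4ccccc4)CC[C@@]2(C)[C@@H]1CC[C@H](C)CC(=O)OC | intermediate
15 | methyl (4S,5S,9R,10S,13S)-18-[(E)-4-acetoxycinnamoyloxy]labd-8(17)-en-15-oate | C=C1CC[C@@H]2[C@@](C)(COC(=O)/C=C/c3ccc(OC(C)=O)cc3)CCC[C@@]2(C)[C@@H]1CC[C@H](C)CC(=O)OC | intermediate
16 | methyl (4S,5S,9R,10S,13S)-18-[(E)-4-hydroxycinnamoyloxy]labd-8(17)-en-15-oate (not isolated) | C=C1CC[C@@H]2[C@@](C)(COC(=O)/C=C/c3ccc(O)cc3)CCC[C@@]2(C)[C@@H]1CC[C@H](C)CC(=O)OC | intermediate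
17 | (4S,5S,9R,10S,13S)-18-[(E)-4-hydroxycinnamoyloxy]labd-8(17)-en-15-oic acid, CNP0389065.1 | C=C1CC[C@@H]2[C@@](C)(COC(=O)/C=C/c3ccc(O)cc3)CCC[C@@]2(C)[C@@H]1CC[C@H](C)CC(=O)O | target

**Step count**
Total steps: 11. Longest linear sequence: 11 (1 → 17).

**Three steps most likely to fail**

Step 8 (key cascade). The C4 radical may add to the cinnamate, the bicyclisation yield may be low, or endocyclic alkene isomers may form; the equatorial placement of C18 rests on analogy with related radical closures, not on a stereospecific mechanism. Fallback: move the coumarate behind the cyclisation. Starting from 9, Ac2O/pyridine gives the epoxy acetate F1. The same Cp2TiCl2/Mn/Me3SiCl/collidine conditions give, through the trimethylsilyl ether F2, the hydroxy acetate F3. PhOC(S)Cl/DMAP converts this into the phenyl thionocarbonate F4, and Bu3SnH/AIBN reduces it to the 18-acetate F5. K2CO3 in MeOH frees the 18-alcohol F6, and EDC/DMAP coupling of F6 with 10 returns to the route at 15.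

Step 5 (SeO2 oxidation). Three trisubstituted alkenes compete, and over-oxidation to the enal lowers the yield. Fallback: single out the terminal alkene by bromohydrin formation and rebuild the allylic alcohol by olefination. Starting from 7, NBS in aqueous THF at 0 °C gives the terminal bromohydrin F7, and K2CO3 in MeOH closes it to the terminal epoxide F8. H5IO6 in THF/Et2O cleaves this to the aldehyde F9. Wittig reaction with Ph3P=C(CH3)CHO in toluene at 90 °C gives the (E)-enal F10, and NaBH4/CeCl3 in MeOH returns to the route at 8.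

Step 10 (deoxygenation, together with its precursor step 9). The C3 hydroxyl is hindered, the coumarate could migrate from O18 to O3 under DMAP, and tin radicals may attack or isomerise the cinnamate. Fallback: remove C3–O by way of the ketone. Starting from 13, Dess–Martin periodinane/NaHCO3 gives the 3-ketone F11, and TsNHNH2 in EtOH with catalytic AcOH at 60 °C gives the tosylhydrazone F12. Catecholborane in CHCl3 followed by NaOAc·3H2O at reflux returns to the route at 15.

**Further compounds**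
F1 | step 8 | methyl (3S,6E,10E)-13-[(2R,3R)-3-(acetoxymethyl)-3-methyloxiran-2-yl]-3,7,11-trimethyltrideca-6,10-dienoate | COC(=O)C[C@@H](C)CC/C=C(\C)CC/C=C(\C)CC[C@H]1O[C@]1(C)COC(C)=O
F2 | step 8 | methyl (3R,4S,5S,9R,10S,13S)-18-acetoxy-3-(trimethylsilyloxy)labd-8(17)-en-15-oate | C=C1CC[C@@H]2[C@@](C)(COC(C)=O)[C@H](O[Si](C)(C)C)CC[C@@]2(C)[C@@H]1CC[C@H](C)CC(=O)OC
F3 | step 8 | methyl (3R,4S,5S,9R,10S,13S)-18-acetoxy-3-hydroxylabd-8(17)-en-15-oate | C=C1CC[C@@H]2[C@@](C)(COC(C)=O)[C@H](O)CC[C@@]2(C)[C@@H]1CC[C@H](C)CC(=O)OC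
F4 | step 8 | methyl (3R,4S,5S,9R,10S,13S)-18-acetoxy-3-(phenoxythiocarbonyloxy)labd-8(17)-en-15-oate | C=C1CC[C@@H]2[C@@](C)(COC(C)=O)[C@H](OC(=S)Oc3ccccc3)CC[C@@]2(C)[C@@H]1CC[C@H](C)CC(=O)OC
F5 | step 8 | methyl (4S,5S,9R,10S,13S)-18-acetoxylabd-8(17)-en-15-oate | C=C1CC[C@@H]2[C@@](C)(COC(C)=O)CCC[C@@]2(C)[C@@H]1CC[C@H](C)CC(=O)OC
F6 | step 8 | methyl (4S,5S,9R,10S,13S)-18-hydroxylabd-8(17)-en-15-oate | C=C1CC[C@@H]2[C@@](C)(CO)CCC[C@@]2(C)[C@@H]1CC[C@H](C)CC(=O)OC
F7 | step 5 | methyl (3S,6E,10E)-14-bromo-15-hydroxy-3,7,11,15-tetramethylhexadeca-6,10-dienoate (both C14 epimers) | COC(=O)C[C@@H](C)CC/C=C(\C)CC/C=C(\C)CCC(Br)C(C)(C)O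
F8 | step 5 | methyl (3S,6E,10E)-13-(3,3-dimethyloxiran-2-yl)-3,7,11-trimethyltrideca-6,10-dienoate (both epoxide epimers) | COC(=O)C[C@@H](C)CC/C=C(\C)CC/C=C(\C)CCC1OC1(C)C
F9 | step 5 | methyl (3S,6E,10E)-3,7,11-trimethyl-14-oxotetradeca-6,10-dienoate | COC(=O)C[C@@H](C)CC/C=C(\C)CC/C=C(\C)CCC=O
F10 | step 5 | methyl (3S,6E,10E,14E)-3,7,11,15-tetramethyl-16-oxohexadeca-6,10,14-trienoate | COC(=O)C[C@@H](C)CC/C=C(\C)CC/C=C(\C)CC/C=C(\C)C=O
F11 | step 10 | methyl (4S,5S,9R,10S,13S)-18-[(E)-4-acetoxycinnamoyloxy]-3-oxolabd-8(17)-en-15-oate | C=C1CC[C@@H]2[C@@](C)(COC(=O)/C=C/c3ccc(OC(C)=O)cc3)C(=O)CC[C@@]2(C)[C@@H]1CC[C@H](C)CC(=O)OC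
F12 | step 10 | C3 p-toluenesulfonylhydrazone of F11 | C=C1CC[C@@H]2[C@@](C)(COC(=O)/C=C/c3ccc(OC(C)=O)cc3)C(=NNS(=O)(=O)c4ccc(C)cc4)CC[C@@]2(C)[C@@H]1CC[C@H](C)CC(=O)OC
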